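## Retrosynthetic overview

1. The target is traced back to its 5-O-methyl ether, (2S)-5,6,7,3',4'-pentamethoxyflavanone. The C5–OMe group lies peri to the C4 carbonyl, so it can be cleaved last by chelation.
2. Ring C is the only ring to be made, since rings A and B are bought. It is opened at O1–C2 and C4–C4a at once, and O1 is re-tied to C4 as a temporary ester tether. This gives the achiral, isomeric 3,4,5-trimethoxyphenyl 3,4-dimethoxycinnamate.
3. In the forward direction, light moves the acyl group from O1 to C4a (photo-Fries). A chiral bifunctional catalyst then closes O1 onto C2 (oxa-Michael) in the same flask, which funnels all E/Z isomers into the (2S) centre.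
4. Enabling feature: in ring C the C2–O1 bond is β to the C4 carbonyl and C4a is ortho to O1. The 5,6,7-trioxygenated ring A maps onto a C2v-symmetric 3,4,5-trimethoxyphenoxy group, with two equivalent ortho carbons, a blocked para carbon and a single free OH after the shift.
5. The ester comes from 3,4,5-trimethoxyphenol and 3,4-dimethoxycinnamic acid.

Key step: step 2

Assumption: one of the two pseudo-enantiomeric cinchona thioureas is taken to direct O1 to the Si face of the chalcone β-carbon, which gives (2S). The one with this sense of induction has to be assigned by a test on the substrate.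

## Route

Step 1
Reactants: 1 3,4,5-trimethoxyphenol; 2 (E)-3,4-dimethoxycinnamic acid
Product: 3 3,4,5-trimethoxyphenyl (E)-3,4-dimethoxycinnamate
Conditions: DCC (1.1 equiv), DMAP (10 mol %), CH2Cl2, 0 °C to rt; filter, recrystallise (DMAP-free)
Reagents that add atoms: none
Why: Steglich esterification, in which DCC turns the acid into the O-acylisourea and DMAP relays the acyl group to the phenol oxygen under neutral conditions that leave the alkene and all aryl methyl ethers untouched; no stereocentre is formed.

Step 2
Reactants: 3 3,4,5-trimethoxyphenyl (E)-3,4-dimethoxycinnamate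
Product: 8 (2S)-5,6,7,3',4'-pentamethoxyflavanone, via (Z)-cinnamate photoisomer 4 (not isolated), via ortho-acyl cyclohexadienone 5 (not isolated), via (E)-2'-hydroxychalcone 6 (not isolated), via (Z)-2'-hydroxychalcone 7 (not isolated)
Conditions: hν (300–310 nm), degassed toluene (0.01 M), FEP flow coil, 20 °C; then dark, concentrate in the same flask to 0.1 M, 9-amino(9-deoxy)-epi-quinine or -epi-quinidine 3,5-bis(trifluoromethyl)phenyl thiourea (10 mol %, the appropriate pseudo-enantiomer for (2S)-8), 0 °C
Reagents that add atoms: none
Why: Proposed new method: excitation of the cinnamate chromophore of 3 (its E/Z scrambling to 4 costs nothing) homolyses the aryl O–acyl tether, and the solvent-caged 3,4,5-trimethoxyphenoxyl/cinnamoyl radical pair, whose α,β-unsaturated acyl radical does not lose CO, recombines at an ortho carbon to dienone 5, which tautomerises to the hydrogen-bonded chalcones 6 and 7 and thereby makes the C4–C4a bond. In the dark the bifunctional catalyst takes the 2'-OH proton with its quinuclidine nitrogen, holds the C4 carbonyl with its thiourea N–H pair and closes ring C by a 6-endo-trig oxa-Michael addition that makes the O1–C2 bond. The closest known reaction types are the photo-Fries rearrangement of aryl cinnamates to 2'-hydroxychalcones, the one-pot photo-Fries/base-induced oxa-Michael route from aryl 3-methylbut-2-enoates to 2,2-dimethylchroman-4-ones and the cinchona-thiourea cyclisation of 2'-hydroxychalcones; what is new is their coupling in one flask, which is reasonable because the photochemical stage is a reagent-free isomerisation that leaves no acid, base or salt able to run a racemic background closure. C2, the only stereocentre, is set by the catalyst, which should deliver O1 to the Si face of the β-carbon of the s-cis enone 6, and 7 is fed into 6 by light and by reversible conjugate addition of the amine, so that all alkene isomers converge on (2S)-8. Site selectivity is secured by the substrate: the two ortho carbons of the C2v-symmetric aryloxy group are equivalent, its para carbon is blocked by OMe and only one free OH exists, so only the 5,6,7-pattern can form, and in the absence of acid no 4-aryl-dihydrocoumarin is expected. The 6'-OMe group (later C5–OMe) twists the aroyl unit and shifts the chalcone/flavanone equilibrium far towards 8, which keeps the retro-reaction, the only racemisation channel, slow at 0 °C.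

Step 3
Reactants: 8 (2S)-5,6,7,3',4'-pentamethoxyflavanone
Product: 9 (2S)-5-hydroxy-6,7,3',4'-tetramethoxyflavanone (target)
Conditions: BCl3 (1.5 equiv, 1 M in CH2Cl2), CH2Cl2, −78 to −20 °C; then ice-cold 1 M HCl
Reagents that add atoms: none
Why: Chelation-directed Lewis-acid ether cleavage, in which BCl3 binds the C4 carbonyl and the peri O5 in a six-membered chelate so that chloride removes only this methyl group by SN2, the four other aryl methyl ethers (no neighbouring carbonyl) survive at low temperature, and C2 is left alone because no base is present and the cold, short exposure should not open the C2–O1 bond.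

## Compound list

1 | 3,4,5-trimethoxyphenol | COc1cc(O)cc(OC)c1OC | starting material
2 | (E)-3-(3,4-dimethoxyphenyl)prop-2-enoic acid | COc1ccc(/C=C/C(=O)O)cc1OC | starting material
3 | 3,4,5-trimethoxyphenyl (E)-3-(3,4-dimethoxyphenyl)prop-2-enoate | COc1ccc(/C=C/C(=O)Oc2cc(OC)c(OC)c(OC)c2)cc1OC | intermediate
4 | 3,4,5-trimethoxyphenyl (Z)-3-(3,4-dimethoxyphenyl)prop-2-enoate (photoisomer of 3) | COc1ccc(/C=C\C(=O)Oc2cc(OC)c(OC)c(OC)c2)cc1OC | intermediate
5 | 6-[3-(3,4-dimethoxyphenyl)prop-2-enoyl]-3,4,5-trimethoxycyclohexa-2,4-dien-1-one (racemic at C6, E/Z mixture; keto tautomer of the chalcone) | COc1ccc(C=CC(=O)C2C(=O)C=C(OC)C(OC)=C2OC)cc1OC | intermediate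
6 | (E)-3-(3,4-dimethoxyphenyl)-1-(6-hydroxy-2,3,4-trimethoxyphenyl)prop-2-en-1-one | COc1ccc(/C=C/C(=O)c2c(O)cc(OC)c(OC)c2OC)cc1OC | intermediate
7 | (Z)-3-(3,4-dimethoxyphenyl)-1-(6-hydroxy-2,3,4-trimethoxyphenyl)prop-2-en-1-one | COc1ccc(/C=C\C(=O)c2c(O)cc(OC)c(OC)c2OC)cc1OC | intermediate
8 | (2S)-2-(3,4-dimethoxyphenyl)-5,6,7-trimethoxy-2,3-dihydro-4H-chromen-4-one | COc1ccc([C@@H]2CC(=O)c3c(cc(OC)c(OC)c3OC)O2)cc1OC | intermediate
9 | (2S)-2-(3,4-dimethoxyphenyl)-5-hydroxy-6,7-dimethoxy-2,3-dihydro-4H-chromen-4-one | COc1ccc([C@@H]2CC(=O)c3c(cc(OC)c(OC)c3O)O2)cc1OC | target

Total step count: 3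
Longest linear sequence: 3 steps (1 or 2 → 3 → 8 → 9)

## Steps most likely to fail

**Step 2.**
- The excited cinnamate may spend its energy on E/Z isomerisation, so that O–acyl homolysis is slow.
- Radicals may escape from the solvent cage.
- The growing chalcone may screen the light.
- Some ring closure may take place without the catalyst during irradiation.
- Facial selectivity on a chalcone that carries no activating group at C3 may be insufficient, or may be eroded by reversibility.

The fallback uses known chemistry only, sets out from 1 and comes back at 8. Friedel–Crafts C-acetylation of 1 (Ac2O, BF3·OEt2) should give 1-(6-hydroxy-2,3,4-trimethoxyphenyl)ethan-1-one F1. Condensation with DMF dimethyl acetal should give (E)-3-(dimethylamino)-1-(6-hydroxy-2,3,4-trimethoxyphenyl)prop-2-en-1-one F2. This closes in aqueous HCl/CH2Cl2 to 5,6,7-trimethoxy-4H-chromen-4-one F3. A Rh(I)-catalysed asymmetric 1,4-addition of 3,4-dimethoxyphenylboronic acid (Hayashi–Miyaura reaction) then gives 8. It is run with the enantiomer of an electron-poor atropisomeric bisphosphine of the MeO-F12-BIPHEP type that leads to (2S), in toluene/water at rt. The stereocentre is set by the ligand in an irreversible C–C bond formation.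

**Step 3.**
- Configurational integrity may be lost by Lewis-acid-assisted opening of the benzylic C2–O1 bond, because the 3,4-dimethoxyphenyl group stabilises positive charge at C2.
- Re-closure through the newly freed O5 would then also scramble the ring-A pattern.
- Ether cleavage may continue at O6.

The fallback moves the demethylation to an achiral stage and creates the stereocentre last. It sets out from 1 and comes back at 9. The same three operations as above lead through F1 and F2 to 5,6,7-trimethoxy-4H-chromen-4-one F3. BCl3 in CH2Cl2 then cleaves the peri ether of this robust chromone to 5-hydroxy-6,7-dimethoxy-4H-chromen-4-one F4. The Rh(I)-catalysed asymmetric 1,4-addition of 3,4-dimethoxyphenylboronic acid is run on F4 under the neutral aqueous conditions given above and gives 9 directly. The chelated phenol of F4 is only weakly acidic and should be tolerated.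

**Step 1.**
- Rearrangement of the O-acylisourea to the N-acylurea may compete with acyl transfer to the phenol.
- Traces of DMAP carried forward would trigger an uncatalysed, racemic closure in step 2.

The fallback builds the alkene last instead of the ester. It sets out from 1 and comes back at 3. Heating 1 with Meldrum's acid in toluene should give 3-oxo-3-(3,4,5-trimethoxyphenoxy)propanoic acid F5. A Knoevenagel–Doebner condensation with 3,4-dimethoxybenzaldehyde (pyridine, catalytic piperidine, 60 °C) should then give 3 as the E isomer after decarboxylation.

## Further compounds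

F1 | step 2 | 1-(6-hydroxy-2,3,4-trimethoxyphenyl)ethan-1-one | CC(=O)c1c(O)cc(OC)c(OC)c1OC
F2 | step 2 | (E)-3-(dimethylamino)-1-(6-hydroxy-2,3,4-trimethoxyphenyl)prop-2-en-1-one | CN(C)/C=C/C(=O)c1c(O)cc(OC)c(OC)c1OC
F3 | step 2 | 5,6,7-trimethoxy-4H-chromen-4-one | COc1cc2occc(=O)c2c(OC)c1OC
F4 | step 3 | 5-hydroxy-6,7-dimethoxy-4H-chromen-4-one | COc1cc2occc(=O)c2c(O)c1OC
F5 | step 1 | 3-oxo-3-(3,4,5-trimethoxyphenoxy)propanoic acid | COc1cc(OC(=O)CC(=O)O)cc(OC)c1OC
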